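## Structural features

The target 33 is a germacranolide: a ten-membered carbocycle (C1–C10) fused trans across C7–C8 to an α-methylene-γ-butyrolactone (C7, C8, O8, C12, C11, with exocyclic C11=C13). The carbocycle holds two trisubstituted alkenes, C1=C10 (E, methyl C14) and C4=C5, in which C3 and C6 are cis (cis in the ring, but E by the sequence rule because C15 bears oxygen). Three contiguous stereocentres line one edge of the ring: C6 (R, free secondary allylic hydroxyl), C7 (S) and C8 (S, lactone oxygen). O6 and O8 lie on the same face (α) and both are trans to the C7–C11 bond. The primary allylic O15 carries a (Z)-2-(hydroxymethyl)but-2-enoyl ester whose carbonyl is cis to the β-methyl group. Fragile elements are the conjugate-acceptor lactone, the Z-enoate (isomerised by nucleophilic catalysts), the 1,5-diene in a medium ring (transannular cyclisation with acid, Cope shift on heating) and the 6-hydroxyl beside the lactone (translactonisation under base). The real difficulty is a ten-membered ring with two defined alkene geometries and three adjacent stereocentres on a mobile ring, together with the need to tell five oxygens apart. The key step uses the array O6–C6–C7–C11=C13: a homoallylic alcohol whose carbinol carbon C6 is bonded to the carbon (C7) that carries the methylene unit, which is the retron of a [2,3]-Wittig shift of an ether oxygen bridging C6 and C13 in a 13-membered ring.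

## Logic of the disconnections

33 ⇒ 32. The O–Si bonds on O6 and on the side-chain oxygen are cut last. A free O6–H beside the lactone invites translactonisation under base, and a free side-chain CH2OH would be oxidised during lactone formation. No skeletal simplification results, but every earlier step runs on a compound without these hydroxyls. The forward step needs fluoride under acidic buffering that spares the methylene lactone, the Z-enoate and the diene.

32 ⇒ 29. The lactone bond C12–O8 is cut and C12 returned to the alcohol level. A 2-methylene-1,4-diol is the standard precursor of an α-methylene-γ-lactone, and the conjugate acceptor is thereby absent from all earlier chemistry. The forward step needs an oxidant that touches only the single free allylic alcohol, and O6 must be blocked so that only O8 can close.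

29 ⇒ 28 ⇒ 27. The O–Si bonds on O8/O12 (triethylsilyl) and on O6 (tert-butyldimethylsilyl) are exchanged. This is what makes O8 and O6, both secondary and both next to C7, different. The demand is a silylation of the hindered O6–H and then a methanolysis that removes two triethylsilyl groups without loss of the primary tert-butyldimethylsilyl ether on the side chain.

27 ⇒ 21 + 26. The ester C–O bond at O15 is cut, which separates the side chain as an acid and leaves a diol. Acylation is placed before lactone formation so that no base meets the 6-hydroxy lactone. The forward step must pick the primary over the secondary hydroxyl and must not isomerise the Z-enoate, so the alcohol is activated and not the acid.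

21 ⇒ 19 (key). C6–C7 is cut and O6 is reconnected to C13. The ten-membered ring with two new stereocentres and the exocyclic methylene becomes a 13-membered diallylic ether with one stereocentre, which can be closed without medium-ring strain. The given structures of 19 and 21 were checked against 33 and need no change (C8 is S in both; C3/C6 cis; C8/C13 trans). One wording is corrected: the C7=C11 bond of 19 is trans along the ring but Z by the sequence rule, and C4=C5 is E by that rule. The substituents of 19 are kept: O15–H is free so that its alkoxide cannot be expelled from the C6 allyl anion, and O8/O12 are triethylsilyl ethers because they must later leave before the silyl group on O6. The description gives no element that tells C6 from C13 and ignores the new C6 alkoxide sitting 1,3 to the O8 silyl ether. Two structural remedies were weighed and rejected: a C6 stannane for tin–lithium exchange (the macrocycle becomes much harder to reach and C6 becomes a stereocentre), and a free O8–H (it removes the O6/O8 distinction needed for the lactone). The remedy adopted is operational: kinetic lithiation at low temperature, a cold acidic quench, and a fallback that makes the same bond another way.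

19 ⇒ 18 ⇒ 16. The O15 benzyl-type ether is restored, since no benzylic ether may be present with the base, and the ring bond C1–C2 is cut. This gives an open-chain ether with an alkenyl iodide at C1 and a vinyl group (C2=C3) on C4. The forward step is a hydroboration that must select the one monosubstituted alkene, followed by a B-alkyl Suzuki ring closure at high dilution.

16 ⇒ 15 + 13. The ether bond O–C13 is cut, giving an allylic bromide and an allylic alcohol of similar size. The oxygen is taken from O6 and the electrophile from C13 so that no alkoxide is ever formed on C13 next to the C12 silyl ether, where silyl migration would scramble the alkene geometry. The forward step needs SN2 at C13 without SN2′ at C7.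

15 ⇒ 4 + 14. The C4–C3 bond is cut, so C2 and C3 come from a vinyl metal and the ring-cis geometry is stored in an iodoalkene. The coupling must retain geometry.

13 ⇒ 12 ⇒ 11. C13–Br and then O13–H are traced to the benzyl-type ether that has marked C13 since step 1. The demand is oxidative ether cleavage and bromination that leave two triethylsilyl ethers and the alkenyl iodide alone.

11 ⇒ 9. C10–C14 and C1–I are cut together, returning to a terminal alkyne. The forward carbometalation must be syn and place methyl on C10 to give E C1=C10.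

9 ⇒ 8 ⇒ 7. The two O–Si bonds are cut, then C11–C12. C12 is brought in on the iodine-bearing carbon, so that C12 (cis to C8) and C13 (trans) are distinguished by their origin and not by a selective reaction. The coupling must retain geometry and tolerate a free alkyne.

7 ⇒ 5 + 6. C8–C9 is cut, which removes the only stereocentre made by reagent control. The forward step is an enantioselective propargylation of an enal.

5 ⇒ 4 ⇒ 2 ⇒ 1. The aldehyde is taken back to the alcohol, the C–I and C–H bonds across the alkene to an alkyne, and the benzyl-type ether to the symmetric diol. Both halves of 19 thus come from 4, whose Z geometry is fixed by a hydroxyl-directed anti addition.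

26 ⇒ 25 ⇒ 24 ⇒ 22. Hydrolysis and silylation are undone, then the C–CH2OH bond and the vinylic C–H bond are cut back to an ynoate. The forward syn hydrometalation and trapping with formaldehyde must give the Z-enoate.

## Other disconnections considered

Alternative 1: The cut is C8–C9 (with C1–C6 re-formed in the backward sense), so the ten-membered ring shrinks to a perillyl-type six-membered ring (C1–C6). This ring carries a 2-propenyl group (C10, C9, C14) on C1 and a 2-silylvinyl group (C7=C8) on the C6 carbinol. Forward, the potassium alkoxide undergoes an anionic oxy-Cope [3,3] shift to the C6 enolate, which is protonated to the 8-silyl dienone A1.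
- In its favour: the ring-cis C4=C5 bond is inherited from the cyclohexene, E C1=C10 follows from a chair-like transition state, the enolate makes the shift irreversible, no high dilution is needed, and silicon on C8 is a masked hydroxyl.
- Against it here: A1 has neither C11–C13 nor the stereocentres C6 and C7. The three-carbon unit must be attached α to the C6 ketone in competition with enolisation towards C5, the ketone must be reduced to the 6α-alcohol on a mobile ring, and the C–Si bond must be oxidised beside three alkenes.
- Structure: the alternative is the better plan for the C4=C5 geometry and the equal of the chosen plan for C1=C10. The chosen key step, however, delivers C6, C7 and the methylene at once.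
- Mechanism: the oxy-Cope shift is more certain to take its course than a lithiation that must choose C6 over C13, so here the alternative is better. Its weak point is moved to the later enolate chemistry.
- Step economy: it should be shorter up to the ring and clearly longer after it, so the totals are expected to be similar.

Alternative 2: The cut is C3–C4, made on a compound that already holds the 8,12-lactone (without C13) and all three stereocentres. Forward, 9-BBN adds to the terminal C2=C3 alkene of a dienyl arm and palladium couples the C3 borane with a Z C4 iodoalkene, closing the ring to lactone A2.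
- In its favour: C6, C7 and C8 are set before ring closure by open-chain or lactone-bound stereocontrol that does not depend on a macrocycle conformation. The conditions are neutral and catalytic, and methylenation of the lactone afterwards is routine.
- Against it here: direct end-to-end closure of a ten-membered ring holding an E trisubstituted alkene and a trans-fused lactone is the least favourable case for this coupling. Protodeboronation, β-hydride elimination and oligomerisation are expected to compete.
- Structure: the alternative is the equal of the chosen plan for C4=C5 (both store the geometry in an iodoalkene) and the better one for the security of the three stereocentres. The chosen plan is better for ring formation, since it closes a 13-membered ring and reaches the ten-membered ring by a five-centre shift.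
- Mechanism: the alternative is better in functional-group tolerance, having no organolithium.
- Step economy: about equal, with C13 still to be added.

Alternative 3: The cut is C2–C3 (with C5–C10 re-formed in the backward sense). The ring is traced to a carvone-type six-membered ring (C5–C10) that already carries O6, the C7 side unit with C11–C13 and O8. It also carries a 1-(methoxycarbonyl)vinyl group (C3=C4, C15) on the C5 carbinol and a vinyl group (C1=C2) on the quaternary C10. Forward, the potassium alkoxide rearranges by [3,3] shift to a ten-membered β-keto ester enolate that is O-triflated in the same flask to A3.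
- In its favour: all three stereocentres are set on a cyclohexane chair, C11–C13 are present from the start, E C1=C10 comes from the chair transition state, and the C4=C5 geometry comes from the chelated enolate.
- Against it here: the rearrangement substrate is densely functionalised and would need a long linear build-up. Its alkoxide sits beside an acrylate and beside silyl ethers, and C5 and C15 must afterwards be brought to the right oxidation level (triflate reduction, ester reduction).
- Structure: the alternative is better for the stereocentres and equal for C1=C10.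
- Mechanism: it is the equal of the chosen plan as an anionic sigmatropic ring-size change, and better in regiochemical certainty.
- Step economy: the chosen plan is expected to be clearly shorter.

Key step: step 14

Remark: germacrane numbering (C1–C15, O6, O8, O12, O15) is used for all intermediates. In step 4 the (S)-configured phosphoric acid is assumed, by analogy with other alkenyl aldehydes, to give the (S)-carbinol; if the sense is the opposite, its enantiomer is used.

## Steps

Step 1
Reactants: 1 but-2-yne-1,4-diol
Product: 2 4-[(4-methoxybenzyl)oxy]but-2-yn-1-ol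
Conditions: 1 (3 equiv), NaH (1 equiv), 4-methoxybenzyl chloride (1 equiv), Bu4NI (cat.), THF/DMF, 0 °C to rt
Reagents that add atoms: 4-methoxybenzyl chloride, COc1ccc(CCl)cc1
Why: Williamson etherification; the excess of the cheap symmetric diol keeps double alkylation low, and the remaining hydroxyl is the directing group of step 2.

Step 2
Reactants: 2 4-[(4-methoxybenzyl)oxy]but-2-yn-1-ol
Product: 4 (2Z)-3-iodo-4-[(4-methoxybenzyl)oxy]but-2-en-1-ol, via cyclic alkenylalanate 3 (not isolated)
Conditions: NaAlH2(OCH2CH2OMe)2 (1.5 equiv), THF, 0 °C; then I2, THF, −78 to 0 °C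
Reagents that add atoms: iodine, [I][I]
Why: Hydroxyl-directed trans-hydroalumination of a propargylic alcohol: hydride goes from the alkoxide-bound aluminium to the near alkyne carbon and aluminium ends on the far carbon in a five-membered ring; iodinolysis with retention gives the Z iodoalkene. This one geometry serves twice, for ring-cis C4=C5 and for C7=C11 with C12 cis to C8.

Step 3
Reactants: 4 (2Z)-3-iodo-4-[(4-methoxybenzyl)oxy]but-2-en-1-ol
Product: 5 (2Z)-3-iodo-4-[(4-methoxybenzyl)oxy]but-2-enal
Conditions: MnO2 (15 equiv), CH2Cl2, rt, dark; used at once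
Reagents that add atoms: none
Why: Neutral allylic oxidation with MnO2; the Z β-iodoenal is kept from acid, base and light, which would equilibrate it to the E isomer.

Step 4
Reactants: 5 (2Z)-3-iodo-4-[(4-methoxybenzyl)oxy]but-2-enal; 6 allenylboronic acid pinacol ester
Product: 7 (4S,5Z)-6-iodo-7-[(4-methoxybenzyl)oxy]hept-5-en-1-yn-4-ol
Conditions: 6 (1.5 equiv), (S)-TRIP phosphoric acid (5 mol%), 4 Å MS, toluene, 0 °C
Reagents that add atoms: none
Why: Chiral Brønsted acid catalysed propargylboration of an aldehyde; the allenylboronate reacts at its γ-carbon through a closed six-membered transition state held by the phosphoric acid, which selects one aldehyde face and sets C8 as S. The product carries the terminal alkyne that becomes C10/C1.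

Step 5
Reactants: 7 (4S,5Z)-6-iodo-7-[(4-methoxybenzyl)oxy]hept-5-en-1-yn-4-ol
Product: 8 (2E,4S)-2-{[(4-methoxybenzyl)oxy]methyl}hept-2-en-6-yne-1,4-diol
Conditions: Bu3SnCH2OH (1.5 equiv), Pd(PPh3)4 (5 mol%), 1,4-dioxane, 85 °C
Reagents that add atoms: (tributylstannyl)methanol, OC[Sn](CCCC)(CCCC)CCCC
Why: Stille coupling of an alkenyl iodide with the hydroxymethyl stannane, with retention of geometry: C12 enters cis to C8 and C13 stays trans. No copper salt or amine is present, so the terminal alkyne does not couple.

Step 6
Reactants: 8 (2E,4S)-2-{[(4-methoxybenzyl)oxy]methyl}hept-2-en-6-yne-1,4-diol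
Product: 9 (4S,5Z)-7-[(4-methoxybenzyl)oxy]-4-(triethylsilyloxy)-6-[(triethylsilyloxy)methyl]hept-5-en-1-yne
Conditions: Et3SiCl (2.5 equiv), imidazole (4 equiv), DMF, 0 °C to rt
Reagents that add atoms: chlorotriethylsilane, CC[Si](Cl)(CC)CC
Why: Standard silylation of a primary and a secondary hydroxyl; O8 and O12 receive the same labile group in one operation.

Step 7
Reactants: 9 (4S,5Z)-7-[(4-methoxybenzyl)oxy]-4-(triethylsilyloxy)-6-[(triethylsilyloxy)methyl]hept-5-en-1-yne
Product: 11 (1E,4S,5Z)-1-iodo-7-[(4-methoxybenzyl)oxy]-2-methyl-4-(triethylsilyloxy)-6-[(triethylsilyloxy)methyl]hepta-1,5-diene, via alkenylalane 10 (not isolated)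
Conditions: Me3Al (3 equiv), Cp2ZrCl2 (0.3 equiv), CH2Cl2, 0 °C to rt; then I2, THF, −30 to 0 °C
Reagents that add atoms: trimethylaluminium, C[Al](C)C; iodine, [I][I]
Why: Negishi zirconium-catalysed carboalumination: syn addition of methyl and aluminium to the terminal alkyne with methyl on the inner carbon (C10), then iodinolysis with retention, gives E C1=C10 with C14 in place. Homopropargylic silyl ethers are usual substrates.

Step 8
Reactants: 11 (1E,4S,5Z)-1-iodo-7-[(4-methoxybenzyl)oxy]-2-methyl-4-(triethylsilyloxy)-6-[(triethylsilyloxy)methyl]hepta-1,5-diene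
Product: 12 (2Z,4S,6E)-7-iodo-6-methyl-4-(triethylsilyloxy)-2-[(triethylsilyloxy)methyl]hepta-2,6-dien-1-ol
Conditions: DDQ (1.3 equiv), CH2Cl2/pH 7 buffer 10:1, 0 °C
Reagents that add atoms: none
Why: Oxidative cleavage of a 4-methoxybenzyl ether by hydride abstraction; buffered, non-acidic conditions keep both triethylsilyl ethers and the alkenyl iodide.

Step 9
Reactants: 12 (2Z,4S,6E)-7-iodo-6-methyl-4-(triethylsilyloxy)-2-[(triethylsilyloxy)methyl]hepta-2,6-dien-1-ol
Product: 13 (1E,4S,5E)-6-(bromomethyl)-1-iodo-2-methyl-4,7-bis(triethylsilyloxy)hepta-1,5-diene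
Conditions: CBr4 (1.3 equiv), PPh3 (1.4 equiv), 2,6-lutidine (2 equiv), CH2Cl2, −20 to 0 °C
Reagents that add atoms: carbon tetrabromide, BrC(Br)(Br)Br
Why: Appel bromination of a primary allylic alcohol by SN2 on the alkoxyphosphonium salt; no alkoxide is formed next to the C12 silyl ether, and lutidine buffers traces of HBr.

Step 10
Reactants: 4 (2Z)-3-iodo-4-[(4-methoxybenzyl)oxy]but-2-en-1-ol; 14 tributyl(vinyl)stannane
Product: 15 (2E)-3-{[(4-methoxybenzyl)oxy]methyl}penta-2,4-dien-1-ol
Conditions: 14 (1.3 equiv), Pd(PPh3)4 (5 mol%), CuI (10 mol%), DMF, rt to 40 °C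
Reagents that add atoms: none
Why: Stille coupling with retention: the vinyl group (C3, C2) takes the place of iodine cis to C6, which fixes the ring-cis C4=C5 bond. The free C6 hydroxyl is tolerated.

Step 11
Reactants: 15 (2E)-3-{[(4-methoxybenzyl)oxy]methyl}penta-2,4-dien-1-ol; 13 (1E,4S,5E)-6-(bromomethyl)-1-iodo-2-methyl-4,7-bis(triethylsilyloxy)hepta-1,5-diene
Product: 16 (1E,4S,5Z)-1-iodo-6-[({(2E)-3-{[(4-methoxybenzyl)oxy]methyl}penta-2,4-dien-1-yl}oxy)methyl]-2-methyl-4,7-bis(triethylsilyloxy)hepta-1,5-diene
Conditions: 15, NaH (1.2 equiv), THF, 0 °C; then 13, Bu4NI (0.1 equiv), 0 °C to rt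
Reagents that add atoms: none
Why: Williamson etherification by SN2 at the primary allylic bromide; SN2′ at C7 is blocked by the C8 branch. The alkoxide is on O6, so none arises next to the C12 silyl ether.

Step 12
Reactants: 16 (1E,4S,5Z)-1-iodo-6-[({(2E)-3-{[(4-methoxybenzyl)oxy]methyl}penta-2,4-dien-1-yl}oxy)methyl]-2-methyl-4,7-bis(triethylsilyloxy)hepta-1,5-diene
Product: 18 (3E,7E,10S,11Z)-4-{[(4-methoxybenzyl)oxy]methyl}-8-methyl-10-(triethylsilyloxy)-12-[(triethylsilyloxy)methyl]-1-oxacyclotrideca-3,7,11-triene, via B-alkyl-9-BBN adduct 17 (not isolated)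
Conditions: 9-BBN (2 equiv), THF, rt; then added over 10 h to Pd(dppf)Cl2 (15 mol%), AsPh3 (30 mol%), Cs2CO3 (4 equiv), DMF/THF/H2O, 45 °C, 1 mM
Reagents that add atoms: none
Why: 9-BBN adds to the only monosubstituted alkene (boron on C2); the intramolecular B-alkyl Suzuki–Miyaura coupling with the unhindered E alkenyl iodide forms C1–C2 with retention and closes the 13-membered ring. Slow addition at high dilution favours ring closure over oligomers.

Step 13
Reactants: 18 (3E,7E,10S,11Z)-4-{[(4-methoxybenzyl)oxy]methyl}-8-methyl-10-(triethylsilyloxy)-12-[(triethylsilyloxy)methyl]-1-oxacyclotrideca-3,7,11-triene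
Product: 19 [(3E,7E,10S,11Z)-8-methyl-10-(triethylsilyloxy)-12-[(triethylsilyloxy)methyl]-1-oxacyclotrideca-3,7,11-trien-4-yl]methanol
Conditions: DDQ (1.2 equiv), CH2Cl2/pH 7 buffer 10:1, 0 °C, short time
Reagents that add atoms: none
Why: Oxidative removal of the 4-methoxybenzyl group, which reacts faster than the allylic ring ethers at 0 °C. The benzylic ether must be gone before the base step, and the diene that DDQ would attack was consumed in step 12.

Step 14
Reactants: 19 [(3E,7E,10S,11Z)-8-methyl-10-(triethylsilyloxy)-12-[(triethylsilyloxy)methyl]-1-oxacyclotrideca-3,7,11-trien-4-yl]methanol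
Product: 21 6α,15-dihydroxy-8α,12-bis(triethylsilyloxy)-7αH-germacra-1(10),4,11(13)-triene (6R,7S,8S), via C6-lithiated lithium alkoxide 20 (not isolated)
Conditions: n-BuLi (2.5 equiv), THF, −78 to −40 °C; AcOH, THF, −78 °C
Reagents that add atoms: none
Why: The first equivalent of n-BuLi turns O15–H into a lithium alkoxide that cannot be expelled from the later allyl anion; the next removes a C6 proton, which is allylic to C4=C5 and α to the ring oxygen, to give 20. 20 rearranges by a concerted suprafacial [2,3]-sigmatropic (Wittig) shift through a five-membered envelope transition state in which C6–C7 forms, O–C13 breaks and C11=C13 becomes the exocyclic methylene; the closest known reaction type is the [2,3]-Wittig ring contraction of 13-membered diallylic ethers to ten-membered homoallylic alcohols of the germacrane type. The ten-membered carbocycle is thus closed transannularly, by contraction of the 13-membered ether across C6/C7, and not end to end. C7: H8 eclipses the C7=C11 plane to avoid allylic 1,3-strain with the C12 silyloxymethyl group, the C9 chain that leads round the ring to C6 lies on one face and the silyloxy group on the other, so C6 bonds anti to O8 (C11 trans to O8). C6: with C8 trans to C13 on the alkene and C5 exo on the envelope, the shift follows the anti pattern of E allyl ethers, which on the ring means O6 trans to C11. The step needs lithiation at C6 and not at C13 (a C13 anion would expel the O8 silanolate or bond to C4); the substrate gives only modest help, in that the C6 methylene on a CH= carbon is the less hindered one, a shift from C13 would have to build a quaternary C4, and the ring conformation is relied on as in the parent ring system. Keeping the mixture below −40 °C and quenching cold with acid prevents the new C6 alkoxide from taking the silyl group from O8.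

Step 15
Reactants: 22 ethyl but-2-ynoate
Product: 24 ethyl (2Z)-2-(hydroxymethyl)but-2-enoate, via alkenylalane 23 (not isolated)
Conditions: i-Bu2AlH (1.2 equiv), N-methylmorpholine N-oxide (1.5 equiv), THF, 0 °C; then CH2O (gas, from paraformaldehyde), 0 °C to rt
Reagents that add atoms: formaldehyde, C=O
Why: Syn hydroalumination of an ynoate places aluminium on the α-carbon and hydrogen on the β-carbon (vinylalumination); trapping with formaldehyde at the α-carbon with retention gives the enoate whose carbonyl is cis to the methyl group, as in the target.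

Step 16
Reactants: 24 ethyl (2Z)-2-(hydroxymethyl)but-2-enoate
Product: 25 ethyl (2Z)-2-{[(tert-butyldimethylsilyl)oxy]methyl}but-2-enoate
Conditions: t-BuMe2SiCl (1.2 equiv), imidazole (2 equiv), CH2Cl2, rt
Reagents that add atoms: tert-butyldimethylsilyl chloride, CC(C)(C)[Si](C)(C)Cl
Why: Routine silylation of a primary alcohol; the silyl ether must outlast the removal of the triethylsilyl groups in step 20.

Step 17
Reactants: 25 ethyl (2Z)-2-{[(tert-butyldimethylsilyl)oxy]methyl}but-2-enoate
Product: 26 (2Z)-2-{[(tert-butyldimethylsilyl)oxy]methyl}but-2-enoic acid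
Conditions: LiOH (3 equiv), THF/MeOH/H2O, 0 °C to rt; aq. HCl to pH 4, 0 °C
Reagents that add atoms: lithium hydroxide, [Li+].[OH-]
Why: Saponification at the acyl carbon; hydroxide does not add reversibly to the hindered trisubstituted enoate at this temperature, so the Z geometry should be kept.

Step 18
Reactants: 21 6α,15-dihydroxy-8α,12-bis(triethylsilyloxy)-7αH-germacra-1(10),4,11(13)-triene; 26 (2Z)-2-{[(tert-butyldimethylsilyl)oxy]methyl}but-2-enoic acid
Product: 27 15-[(2Z)-2-{[(tert-butyldimethylsilyl)oxy]methyl}but-2-enoyloxy]-6α-hydroxy-8α,12-bis(triethylsilyloxy)-7αH-germacra-1(10),4,11(13)-triene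
Conditions: 26 (1.2 equiv), PPh3 (1.3 equiv), diisopropyl azodicarboxylate (1.3 equiv), THF, 0 °C
Reagents that add atoms: none
Why: Mitsunobu esterification: the primary allylic O15–H is activated far faster than the hindered secondary O6–H and is displaced by the carboxylate in an SN2 step. The acid is never turned into an acylating agent, so the Z-enoate cannot isomerise through a nucleophilic catalyst.

Step 19
Reactants: 27 15-[(2Z)-2-{[(tert-butyldimethylsilyl)oxy]methyl}but-2-enoyloxy]-6α-hydroxy-8α,12-bis(triethylsilyloxy)-7αH-germacra-1(10),4,11(13)-triene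
Product: 28 6α-(tert-butyldimethylsilyloxy)-15-[(2Z)-2-{[(tert-butyldimethylsilyl)oxy]methyl}but-2-enoyloxy]-8α,12-bis(triethylsilyloxy)-7αH-germacra-1(10),4,11(13)-triene
Conditions: t-BuMe2SiOTf (1.5 equiv), 2,6-lutidine (3 equiv), CH2Cl2, −78 °C
Reagents that add atoms: tert-butyldimethylsilyl trifluoromethanesulfonate, CC(C)(C)[Si](C)(C)OS(=O)(=O)C(F)(F)F
Why: Silyl triflate and a hindered base silylate the crowded secondary allylic alcohol without forming an alkoxide, so no silyl group moves from O8; O6 is now blocked for the lactone closure.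

Step 20
Reactants: 28 6α-(tert-butyldimethylsilyloxy)-15-[(2Z)-2-{[(tert-butyldimethylsilyl)oxy]methyl}but-2-enoyloxy]-8α,12-bis(triethylsilyloxy)-7αH-germacra-1(10),4,11(13)-triene
Product: 29 6α-(tert-butyldimethylsilyloxy)-15-[(2Z)-2-{[(tert-butyldimethylsilyl)oxy]methyl}but-2-enoyloxy]-8α,12-dihydroxy-7αH-germacra-1(10),4,11(13)-triene
Conditions: PPTS (0.2 equiv), MeOH/CH2Cl2 1:1, 0 °C
Reagents that add atoms: none
Why: Mild acid-catalysed methanolysis removes triethylsilyl ethers much faster than tert-butyldimethylsilyl ethers; the weak acid at 0 °C should not trigger transannular cyclisation of the diene.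

Step 21
Reactants: 29 6α-(tert-butyldimethylsilyloxy)-15-[(2Z)-2-{[(tert-butyldimethylsilyl)oxy]methyl}but-2-enoyloxy]-8α,12-dihydroxy-7αH-germacra-1(10),4,11(13)-triene
Product: 32 6α-(tert-butyldimethylsilyloxy)-15-[(2Z)-2-{[(tert-butyldimethylsilyl)oxy]methyl}but-2-enoyloxy]-7αH-germacra-1(10),4,11(13)-trien-12,8α-olide, via hydroxy enal 30 (not isolated), via lactol 31 (not isolated)
Conditions: MnO2 (25 equiv), CH2Cl2, rt
Reagents that add atoms: none
Why: MnO2 oxidises only the free allylic primary alcohol at C12; the enal is trapped by O8–H as a five-membered lactol, which MnO2 oxidises on to the lactone (oxidative lactonisation of a 2-methylene-1,4-diol). The trans ring fusion follows from the configurations already present at C7 and C8.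

Step 22
Reactants: 32 6α-(tert-butyldimethylsilyloxy)-15-[(2Z)-2-{[(tert-butyldimethylsilyl)oxy]methyl}but-2-enoyloxy]-7αH-germacra-1(10),4,11(13)-trien-12,8α-olide
Product: 33 (6R,7S,8S)-6-hydroxy-15-{[(2Z)-2-(hydroxymethyl)but-2-enoyl]oxy}germacra-1(10),4,11(13)-trien-12,8-olide
Conditions: HF·pyridine, pyridine, THF, 0 °C to rt
Reagents that add atoms: none
Why: Buffered HF·pyridine cleaves both tert-butyldimethylsilyl ethers; the medium is acidic and not basic, so neither translactonisation to O6 nor conjugate addition to the lactone nor enoate isomerisation is expected.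

## Compound list

1 | but-2-yne-1,4-diol | OCC#CCO | starting material
2 | 4-[(4-methoxybenzyl)oxy]but-2-yn-1-ol | COc1ccc(COCC#CCO)cc1 | intermediate
3 | sodium 2,2-bis(2-methoxyethoxy)-3-{[(4-methoxybenzyl)oxy]methyl}-2,5-dihydro-1,2-oxaaluminol-2-uide (cyclic alkenylalanate, formed in the flask) | COCCO[Al-]1(OCCOC)OCC=C1COCc1ccc(OC)cc1.[Na+] | intermediate
4 | (2Z)-3-iodo-4-[(4-methoxybenzyl)oxy]but-2-en-1-ol | OC/C=C(I)/COCc1ccc(OC)cc1 | intermediate
5 | (2Z)-3-iodo-4-[(4-methoxybenzyl)oxy]but-2-enal | O=C/C=C(I)/COCc1ccc(OC)cc1 | intermediate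
6 | allenylboronic acid pinacol ester | C=C=CB1OC(C)(C)C(C)(C)O1 | starting material
7 | (4S,5Z)-6-iodo-7-[(4-methoxybenzyl)oxy]hept-5-en-1-yn-4-ol | C#CC[C@H](O)/C=C(I)/COCc1ccc(OC)cc1 | intermediate
8 | (2E,4S)-2-{[(4-methoxybenzyl)oxy]methyl}hept-2-en-6-yne-1,4-diol | C#CC[C@H](O)/C=C(CO)/COCc1ccc(OC)cc1 | intermediate
9 | (4S,5Z)-7-[(4-methoxybenzyl)oxy]-4-(triethylsilyloxy)-6-[(triethylsilyloxy)methyl]hept-5-en-1-yne | C#CC[C@H](O[Si](CC)(CC)CC)/C=C(CO[Si](CC)(CC)CC)/COCc1ccc(OC)cc1 | intermediate
10 | (E)-alkenyl(dimethyl)alane from 9, aluminium on C1 and methyl on C10 (formed in the flask) | C[Al](C)/C=C(C)/C[C@H](O[Si](CC)(CC)CC)/C=C(CO[Si](CC)(CC)CC)/COCc1ccc(OC)cc1 | intermediate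
11 | (1E,4S,5Z)-1-iodo-7-[(4-methoxybenzyl)oxy]-2-methyl-4-(triethylsilyloxy)-6-[(triethylsilyloxy)methyl]hepta-1,5-diene | I/C=C(C)/C[C@H](O[Si](CC)(CC)CC)/C=C(CO[Si](CC)(CC)CC)/COCc1ccc(OC)cc1 | intermediate
12 | (2Z,4S,6E)-7-iodo-6-methyl-4-(triethylsilyloxy)-2-[(triethylsilyloxy)methyl]hepta-2,6-dien-1-ol | I/C=C(C)/C[C@H](O[Si](CC)(CC)CC)/C=C(CO[Si](CC)(CC)CC)/CO | intermediate
13 | (1E,4S,5E)-6-(bromomethyl)-1-iodo-2-methyl-4,7-bis(triethylsilyloxy)hepta-1,5-diene | I/C=C(C)/C[C@H](O[Si](CC)(CC)CC)/C=C(CO[Si](CC)(CC)CC)/CBr | intermediate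
14 | tributyl(vinyl)stannane | C=C[Sn](CCCC)(CCCC)CCCC | starting material
15 | (2E)-3-{[(4-methoxybenzyl)oxy]methyl}penta-2,4-dien-1-ol | OC/C=C(C=C)/COCc1ccc(OC)cc1 | intermediate
16 | (1E,4S,5Z)-1-iodo-6-[({(2E)-3-{[(4-methoxybenzyl)oxy]methyl}penta-2,4-dien-1-yl}oxy)methyl]-2-methyl-4,7-bis(triethylsilyloxy)hepta-1,5-diene | I/C=C(C)/C[C@H](O[Si](CC)(CC)CC)/C=C(CO[Si](CC)(CC)CC)/COC/C=C(C=C)/COCc1ccc(OC)cc1 | intermediate
17 | B-alkyl-9-borabicyclo[3.3.1]nonane from 16, boron on C2 (formed in the flask) | I/C=C(C)/C[C@H](O[Si](CC)(CC)CC)/C=C(CO[Si](CC)(CC)CC)/COC/C=C(CCB1C2CCCC1CCC2)/COCc1ccc(OC)cc1 | intermediate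
18 | (3E,7E,10S,11Z)-4-{[(4-methoxybenzyl)oxy]methyl}-8-methyl-10-(triethylsilyloxy)-12-[(triethylsilyloxy)methyl]-1-oxacyclotrideca-3,7,11-triene | O1C/C=C(COCc2ccc(OC)cc2)\CC/C=C(C)/C[C@H](O[Si](CC)(CC)CC)/C=C(CO[Si](CC)(CC)CC)/C1 | intermediate
19 | [(3E,7E,10S,11Z)-8-methyl-10-(triethylsilyloxy)-12-[(triethylsilyloxy)methyl]-1-oxacyclotrideca-3,7,11-trien-4-yl]methanol (O bridges C6 and C13; C3/C6 cis; C8/C13 trans) | O1C/C=C(CO)\CC/C=C(C)/C[C@H](O[Si](CC)(CC)CC)/C=C(CO[Si](CC)(CC)CC)/C1 | intermediate
20 | C6-lithio derivative of the lithium O15-alkoxide of 19 (formed in the flask; C6 configurationally labile) | O1C([Li])/C=C(CO[Li])\CC/C=C(C)/C[C@H](O[Si](CC)(CC)CC)/C=C(CO[Si](CC)(CC)CC)/C1 | intermediate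
21 | 6α,15-dihydroxy-8α,12-bis(triethylsilyloxy)-7αH-germacra-1(10),4,11(13)-triene (6R,7S,8S; 1(10)E; C4=C5 ring-cis) | C=C(CO[Si](CC)(CC)CC)[C@@H]1[C@@H](O[Si](CC)(CC)CC)C/C(C)=C/CC/C(CO)=C\[C@H]1O | intermediate
22 | ethyl but-2-ynoate | CC#CC(=O)OCC | starting material
23 | ethyl 2-(diisobutylalumanyl)but-2-enoate, ester cis to methyl (formed in the flask) | CCOC(=O)/C(=C\C)[Al](CC(C)C)CC(C)C | intermediate
24 | ethyl (2Z)-2-(hydroxymethyl)but-2-enoate | CCOC(=O)/C(=C\C)CO | intermediate
25 | ethyl (2Z)-2-{[(tert-butyldimethylsilyl)oxy]methyl}but-2-enoate | CCOC(=O)/C(=C\C)CO[Si](C)(C)C(C)(C)C | intermediate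
26 | (2Z)-2-{[(tert-butyldimethylsilyl)oxy]methyl}but-2-enoic acid | OC(=O)/C(=C\C)CO[Si](C)(C)C(C)(C)C | intermediate
27 | 15-[(2Z)-2-{[(tert-butyldimethylsilyl)oxy]methyl}but-2-enoyloxy]-6α-hydroxy-8α,12-bis(triethylsilyloxy)-7αH-germacra-1(10),4,11(13)-triene | C=C(CO[Si](CC)(CC)CC)[C@@H]1[C@@H](O[Si](CC)(CC)CC)C/C(C)=C/CC/C(COC(=O)/C(=C\C)CO[Si](C)(C)C(C)(C)C)=C\[C@H]1O | intermediate
28 | 6α-(tert-butyldimethylsilyloxy)-15-[(2Z)-2-{[(tert-butyldimethylsilyl)oxy]methyl}but-2-enoyloxy]-8α,12-bis(triethylsilyloxy)-7αH-germacra-1(10),4,11(13)-triene | C=C(CO[Si](CC)(CC)CC)[C@@H]1[C@@H](O[Si](CC)(CC)CC)C/C(C)=C/CC/C(COC(=O)/C(=C\C)CO[Si](C)(C)C(C)(C)C)=C\[C@H]1O[Si](C)(C)C(C)(C)C | intermediate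
29 | 6α-(tert-butyldimethylsilyloxy)-15-[(2Z)-2-{[(tert-butyldimethylsilyl)oxy]methyl}but-2-enoyloxy]-8α,12-dihydroxy-7αH-germacra-1(10),4,11(13)-triene | C=C(CO)[C@@H]1[C@@H](O)C/C(C)=C/CC/C(COC(=O)/C(=C\C)CO[Si](C)(C)C(C)(C)C)=C\[C@H]1O[Si](C)(C)C(C)(C)C | intermediate
30 | 12-aldehyde of 29 (hydroxy enal, formed in the flask) | C=C(C=O)[C@@H]1[C@@H](O)C/C(C)=C/CC/C(COC(=O)/C(=C\C)CO[Si](C)(C)C(C)(C)C)=C\[C@H]1O[Si](C)(C)C(C)(C)C | intermediate
31 | 12,8α-lactol of 30 (formed in the flask; C12 unassigned) | C=C1C(O)O[C@H]2C/C(C)=C/CC/C(COC(=O)/C(=C\C)CO[Si](C)(C)C(C)(C)C)=C\[C@@H](O[Si](C)(C)C(C)(C)C)[C@H]12 | intermediate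
32 | 6α-(tert-butyldimethylsilyloxy)-15-[(2Z)-2-{[(tert-butyldimethylsilyl)oxy]methyl}but-2-enoyloxy]-7αH-germacra-1(10),4,11(13)-trien-12,8α-olide | C=C1C(=O)O[C@H]2C/C(C)=C/CC/C(COC(=O)/C(=C\C)CO[Si](C)(C)C(C)(C)C)=C\[C@@H](O[Si](C)(C)C(C)(C)C)[C@H]12 | intermediate
33 | (6R,7S,8S)-6-hydroxy-15-{[(2Z)-2-(hydroxymethyl)but-2-enoyl]oxy}germacra-1(10),4,11(13)-trien-12,8-olide (CNP0234544.2) | C=C1C(=O)O[C@H]2C/C(C)=C/CC/C(COC(=O)/C(=C\C)CO)=C\[C@@H](O)[C@H]12 | target

## Step count and least certain steps

Total: 22 steps. Longest linear sequence: 18 steps (steps 1–9, 11–14, 18–22). Step 10 branches from 4, and steps 15–17 make the side chain.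

**Step 14 (key step).** The most likely failure is lithiation at C13 in place of C6. The C13 allyl anion is stabilised inductively by the C8 silyloxy group, while the O15 alkoxide lowers the acidity at C6. The C13 anion would then lose silanolate or bond to C4. A second risk is transfer of the silyl group from O8 to the new C6 alkoxide.

Fallback, from 15 and 13, returning at 21: the C6–C7 bond is made between the open-chain halves and the ten-membered ring is closed afterwards.
- 15 is oxidised with MnO2 to (2E)-3-{[(4-methoxybenzyl)oxy]methyl}penta-2,4-dienal F1.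
- 13 and F1 are joined with CrCl2 in THF. The allylchromium reagent from 13 adds through its γ-carbon C7; the anti mode and Felkin control from C8 should give the open-chain (6R,7S,8S)-6-hydroxy-1-iodo-15-[(4-methoxybenzyl)oxy]-8,12-bis(triethylsilyloxy)-1,2-secogermacra-1(10),2,4,11(13)-tetraene F2. The alkenyl iodide is inert without a nickel salt.
- Excess 9-BBN converts F2 into the O,C2-bis(9-borabicyclononyl) derivative F3.
- Slow addition of F3 to Pd(dppf)Cl2, AsPh3 and Cs2CO3 closes C1–C2 to the ten-membered 15-(4-methoxybenzyl) ether of 21 F4.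
- DDQ in buffered CH2Cl2 then gives 21.

**Step 12.** Oligomerisation and protodeboronation of 17 may outrun closure of the 13-membered ring.

Fallback, from 12 and 4, returning at 18: the ring is closed at C3–C4 with the coupling partners exchanged.
- 12 is vinylated with 14 and Pd(PPh3)4 to (2Z,4S,6E)-6-methyl-4-(triethylsilyloxy)-2-[(triethylsilyloxy)methyl]nona-2,6,8-trien-1-ol F5.
- CBr4 and PPh3 convert F5 into (3E,6S,7E)-8-(bromomethyl)-4-methyl-6,9-bis(triethylsilyloxy)nona-1,3,7-triene F6.
- The sodium alkoxide of 4 is alkylated with F6 to the open-chain ether of 4 with F6 through O6 F7, which carries the Z C4 iodide.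
- 9-BBN adds to the terminal C2=C3 alkene to give the C3 B-alkyl-9-borabicyclononane of F7 F8.
- Palladium coupling of F8 at high dilution forms C3–C4 and gives 18.

**Step 4.** Insufficient face selection with this β-iodoenal, or acid-induced Z to E isomerisation of 5 before addition, would erode the single reagent-controlled stereocentre.

Fallback, from 5, returning at 7:
- Zinc dust and propargyl bromide in THF/aq. NH4Cl give racemic (5Z)-6-iodo-7-[(4-methoxybenzyl)oxy]hept-5-en-1-yn-4-ol F9.
- Candida antarctica lipase B with vinyl acetate should acylate the R enantiomer to (4R,5Z)-6-iodo-7-[(4-methoxybenzyl)oxy]hept-5-en-1-yn-4-yl acetate F10 and leave 7, which is separated by chromatography.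

**Step 15.** Incomplete trapping of the alkenylalane 23 by formaldehyde (which oligomerises) and loss of geometry through the aluminium allenolate would lower yield and Z purity.

Fallback, from 22, returning at 24:
- Bu3SnH and Pd(PPh3)4 add syn to 22 to give ethyl (2E)-2-(tributylstannyl)but-2-enoate F11.
- Iodine converts F11 with retention into ethyl (2E)-2-iodobut-2-enoate F12.
- Stille coupling of F12 with Bu3SnCH2OH and Pd(PPh3)4 gives 24.

## Further compounds

F1 | step 14 | (2E)-3-{[(4-methoxybenzyl)oxy]methyl}penta-2,4-dienal | O=C/C=C(C=C)/COCc1ccc(OC)cc1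
F2 | step 14 | (6R,7S,8S)-6-hydroxy-1-iodo-15-[(4-methoxybenzyl)oxy]-8,12-bis(triethylsilyloxy)-1,2-secogermacra-1(10),2,4,11(13)-tetraene | C=C(CO[Si](CC)(CC)CC)[C@H]([C@@H](O[Si](CC)(CC)CC)C/C(C)=C/I)[C@H](O)/C=C(C=C)/COCc1ccc(OC)cc1
F3 | step 14 | O,C2-bis(9-borabicyclo[3.3.1]nonan-9-yl) derivative of F2 | C=C(CO[Si](CC)(CC)CC)[C@H]([C@@H](O[Si](CC)(CC)CC)C/C(C)=C/I)[C@H](OB1C2CCCC1CCC2)/C=C(CCB1C2CCCC1CCC2)/COCc1ccc(OC)cc1
F4 | step 14 | 6α-hydroxy-15-[(4-methoxybenzyl)oxy]-8α,12-bis(triethylsilyloxy)-7αH-germacra-1(10),4,11(13)-triene | C=C(CO[Si](CC)(CC)CC)[C@@H]1[C@@H](O[Si](CC)(CC)CC)C/C(C)=C/CC/C(COCc2ccc(OC)cc2)=C\[C@H]1O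
F5 | step 12 | (2Z,4S,6E)-6-methyl-4-(triethylsilyloxy)-2-[(triethylsilyloxy)methyl]nona-2,6,8-trien-1-ol | C=C/C=C(C)/C[C@H](O[Si](CC)(CC)CC)/C=C(CO[Si](CC)(CC)CC)/CO
F6 | step 12 | (3E,6S,7E)-8-(bromomethyl)-4-methyl-6,9-bis(triethylsilyloxy)nona-1,3,7-triene | C=C/C=C(C)/C[C@H](O[Si](CC)(CC)CC)/C=C(CO[Si](CC)(CC)CC)/CBr
F7 | step 12 | open-chain ether of 4 (through O6) with F6 | C=C/C=C(C)/C[C@H](O[Si](CC)(CC)CC)/C=C(CO[Si](CC)(CC)CC)/COC/C=C(I)/COCc1ccc(OC)cc1
F8 | step 12 | C3 B-alkyl-9-borabicyclo[3.3.1]nonane from F7 | C1CCC2CCCC1B2CC/C=C(C)/C[C@H](O[Si](CC)(CC)CC)/C=C(CO[Si](CC)(CC)CC)/COC/C=C(I)/COCc1ccc(OC)cc1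
F9 | step 4 | racemic (5Z)-6-iodo-7-[(4-methoxybenzyl)oxy]hept-5-en-1-yn-4-ol | C#CCC(O)/C=C(I)/COCc1ccc(OC)cc1
F10 | step 4 | (4R,5Z)-6-iodo-7-[(4-methoxybenzyl)oxy]hept-5-en-1-yn-4-yl acetate | CC(=O)O[C@H](CC#C)/C=C(I)/COCc1ccc(OC)cc1
F11 | step 15 | ethyl (2E)-2-(tributylstannyl)but-2-enoate | CCOC(=O)/C(=C\C)[Sn](CCCC)(CCCC)CCCC
F12 | step 15 | ethyl (2E)-2-iodobut-2-enoate | CCOC(=O)/C(=C\C)I
A1 | alternative 1 | 8-(benzyldimethylsilyl)-15-[(4-methoxybenzyl)oxy]-11,12,13-trinorgermacra-1(10),4-dien-6-one | C[Si](C)(Cc1ccccc1)[C@H]2C/C(C)=C/CC/C(COCc3ccc(OC)cc3)=C\C(=O)C2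
A2 | alternative 2 | 6α,15-bis(tert-butyldimethylsilyloxy)-13-norgermacra-1(10),4-dien-12,8α-olide | C1C(=O)O[C@H]2C/C(C)=C/CC/C(CO[Si](C)(C)C(C)(C)C)=C\[C@@H](O[Si](C)(C)C(C)(C)C)[C@H]12
A3 | alternative 3 | methyl 6α-[(4-methoxybenzyl)oxy]-8α,12-bis(triethylsilyloxy)-5-(trifluoromethylsulfonyloxy)germacra-1(10),4,11(13)-trien-15-oate | C=C(CO[Si](CC)(CC)CC)[C@@H]1[C@@H](O[Si](CC)(CC)CC)C/C(C)=C/CC/C(C(=O)OC)=C(OS(=O)(=O)C(F)(F)F)\[C@H]1OCc2ccc(OC)cc2
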